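## Analysis of the target

The target 20 (C26H36O4) is a 20-membered cyclophane. Ring A is a 1,3,5-trisubstituted benzene (A1 OH, A3 chain, A5 ether oxygen). Ring B is a benzene-1,3-diol (B1 ether oxygen, B2 and B4 OH, B3 and B5 H, B6 chain). The rings are joined by the diaryl ether oxygen A5–O–B1 and by an unbranched strap of fourteen methylene groups, C1 on B6 to C14 on A3. The macrocycle runs through B6, B1, the oxygen, A5, A4, A3 and the fourteen chain carbons.

There is no stereocentre, and a ring of this size should be conformationally mobile, so no stereochemical element has to be set or related to another. The sensitive groups are the three phenols, above all ring B, which is a 1,2,4-trioxygenated and easily oxidised arene. They are best kept as methyl ethers, or not yet aromatic, until late.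

Two things make the synthesis hard. One is the entropic cost of closing a large ring across a flexible fourteen-carbon strap. The other is the ether bond at B1, which lies between two ortho substituents (the B2 oxygen and the chain) on an electron-rich ring and is a poor site for Ullmann or SNAr chemistry.

The strategy rests on reading ring B as a 5-alkylresorcinol that carries its ether oxygen on the carbon next to the alkyl group. B6, B1, B2 and B3 are then the four carbons of an α-aryloxy enone (B6=B1 the alkene, B2 the carbonyl, B3 the methyl group), and B4 and B5 come from a malonate. The O–B1 bond can therefore be made at an sp3 carbon, and the macrocycle closed by olefination between B1 and B6, before ring B exists.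

## Retrosynthetic reasoning

**20 ⇒ 19.** Only the three O–CH3 bonds are cut. Carrying every phenol as its methyl ether to the last step shields the oxidation-prone ring B. The forward reaction is a Lewis-acid ether cleavage that must spare the diaryl ether, which it should because both of its C–O bonds are to sp2 carbon.

**19 ⇒ 18.** No skeletal bond is cut. Ring B is taken back to the oxidation level of a cyclohexane-1,3-dione (B2 and B4 carbonyl, B1 and B6 sp3). This turns a hindered, electron-rich arene into something that carbonyl chemistry can assemble. The forward step must remove two hydrogens and fix both oxygens as methyl ethers. It should do so without a hydrogenation metal, because the hydrogen released in a catalytic dehydrogenation could cleave the α-aryloxy ketone C–O bond of 18 and open the macrocycle.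

**18 ⇒ 16 ⇒ 13 + 14.** The bonds B5–B6 and B3–B4 are cut, and one ester carbon on B5 is removed. This is a [3+3] construction: enone 13 supplies B6, B1, B2 and B3, and malonate 14 supplies B5 and B4 plus a carbon that leaves as carbon dioxide. These bonds are chosen because in 13 the only acceptor carbon is B6, and the only ketone α-carbon that can reach an ester through a six-membered transition state is B3. Regiochemistry is therefore fixed by the skeleton, and both ring B oxygens arrive in the right places.

**13 ⇒ 12 (key disconnection).** The double bond B1=B6 is cut. It lies inside the future ring B, so the macrocycle closes by C=C formation between a stabilised phosphonate carbanion and an aldehyde, a reaction type with a good record for large rings. The other cuts through the macrocycle would be the hindered diaryl ether bond or an unactivated C–C bond of the strap. The forward step must favour intramolecular olefination over oligomerisation.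

**12 ⇒ 11 ⇒ 9 + 10.** The O–B1 bond is cut, and the aldehyde is retraced to a cyclic acetal. The ether bond is formed while B1 is still an sp3 carbenoid carbon derived from diazophosphonate 10, so the phenol of 9 only has to insert into a metal carbenoid. The aldehyde is masked during this step because a free formyl group could trap the carbenoid as a carbonyl ylide.

**9 ⇒ 8 ⇒ 5 + 7 (from 6).** One O–CH3 bond is restored and the aryl–alkyl bond A3–C14 is cut. The symmetric 3,5-dimethoxyphenyl unit of 6 makes the coupling regiochemically trivial. Desymmetrisation is left to a single thiolate demethylation, which stops after the first phenoxide forms.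

**5 ⇒ 4 ⇒ 3 ⇒ 1.** The fifteen carbons of the strap plus B6 are taken as they stand from lactone 1, whose two ends are already differentiated. Ring opening gives a primary bromide for the coupling at one end and an ester at the other, which is brought to the aldehyde level and masked.

## Alternatives that were turned down

**Alternative 1: ring A by benzannulation.**
- Disconnection: ring A itself is taken apart (A3–A4, A1–A6, A4–A5, A1–A2). Target 20 goes back through its ring B dimethyl ether A1 to the acyclic diazo ketone A2, 17-[2-(ethynyloxy)-3,5-dimethoxyphenyl]-1-diazo-3-methylideneheptadecan-2-one.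
- Forward key step: irradiation of A2 causes a Wolff shift of the vinyl group (A3–A4). The vinylketene adds [2+2] to the remote ethynyl ether (A1–A6, A4–A5). Thermal cyclobutenone opening and six-electron closure (A1–A2) then give A1.
- For: ring A emerges with exactly the target pattern (free OH at A1, aryloxy at A5), and ring and macrocycle form in one operation. Only one demethylation follows, so the end game is shorter than in the chosen route. On that point this alternative is stronger.
- Against: the ketene–alkyne cycloaddition would have to be the ring-closing event of a 20-membered ring, with no preorganisation and a short-lived ketene. Dimerisation and adventitious trapping should win unless dilution is extreme. A2 also combines an α-methylene diazo ketone, prone to internal dipolar cycloaddition, with a labile aryl ethynyl ether on a di-ortho-substituted ring. Making that ether still requires the fully substituted ring B phenol first.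
- Comparison: the chosen route spends three more steps after ring closure. In return it closes the ring with a reaction type established for macrocycles and passes only through stable intermediates.

**Alternative 2: ten-carbon strap by double acetylide alkylation.**
- Disconnection: the chain bonds C2–C3 and C12–C13 are cut, giving the diethynyl diaryl ether A4 (1-ethynyl-2-(3-ethynyl-5-methoxyphenoxy)-3,5-dimethoxybenzene) and 1,10-diiododecane A5.
- Forward key step: the dilithium bis-acetylide of A4 is alkylated twice by A5, and the second alkylation closes the ring to the diyne A3. Hydrogenation and demethylation follow.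
- For: it is highly convergent, uses a symmetric C10 piece, needs no redox work on ring B, and is short once A4 is in hand. On step count it is stronger.
- Against: A4 requires the very C–O coupling at the hindered, electron-rich B1 that is hardest to make. The first alkylation is intermolecular and wants concentration, while the second is intramolecular and wants dilution. In one flask the 1:1 intermediate competes with 2:1 and 1:2 adducts and with polymer. Aryl acetylides are also modest nucleophiles toward primary iodides, and elimination competes.
- Comparison: the chosen route never builds a diaryl ether by coupling. Its ring closure is unimolecular, from a substrate with exactly one donor and one acceptor.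

**Alternative 3: SNAr macrocyclisation, then double Dakin oxidation.**
- Disconnection: the B1–O bond is cut, giving the seco compound A7, 5-[14-(3,5-dihydroxyphenyl)tetradecyl]-4-fluorobenzene-1,3-dicarbaldehyde.
- Forward key step: a ring A phenoxide displaces fluoride at B1, which is activated by one ortho and one para formyl group, and gives the macrocyclic dialdehyde A6. A double Dakin oxidation then converts both formyl groups into the B2 and B4 hydroxyls.
- For: formyl-activated SNAr is dependable for macrocyclic diaryl ethers. The nucleophile is a symmetric resorcinol, so either hydroxyl gives the same product and the other remains as the A1 phenol without protection. The end game is two operations. The ring closure is at least as reliable as the olefination chosen here, and the end game is shorter.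
- Against: A7 is a 1,2,3,5-tetrasubstituted fluoroarene with two formyl groups and a long chain ortho to fluorine, which needs a long linear arene synthesis before the key step. The first Dakin migration occurs on a ring that still carries an electron-withdrawing formyl group, where hydride shift to the acid competes with aryl shift. Free electron-rich phenols are also exposed to peroxide and base.
- Comparison: the chosen route offers cheap building blocks (1, 6, 10, 14), an oxygenation pattern of ring B that follows from how the ring is built rather than from a late oxidation, and no oxidant in the presence of free phenols until ring B is protected as its ethers.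

Key step: step 8

Remark on the chemistry: 20 has no stereocentre; the stereocentres of 11, 12 and 15–18 are transient and are carried as racemates or diastereomer mixtures (16–18 drawn as keto forms), since all are lost by step 11. Phane names use 1 = ring A, 2 = O, 3 = ring B or its cyclohexane precursor, 4–17 = the chain, with 1⁵ = A1, 3¹ = B1, 3² = B6, 3³ = B5, 3⁴ = B4, 3⁶ = B2.

## Route

Step 1
Reactants: 1 pentadecanolide (oxacyclohexadecan-2-one)
Product: 3 methyl 15-bromopentadecanoate, via 15-bromopentadecanoic acid 2 (not isolated)
Conditions: HBr (33% in AcOH), 70 °C; evaporate; then MeOH, H2SO4 (cat.), reflux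
Reagents that add atoms: hydrogen bromide (Br); methanol (CO)
Why: Acidolysis of the macrolactone with bromide attack at the primary alkyl carbon should give the ω-bromo acid, and Fischer esterification in the same flask gives the methyl ester. The two chain ends are thereby differentiated in one operation.

Step 2
Reactants: 3 methyl 15-bromopentadecanoate
Product: 4 15-bromopentadecanal
Conditions: iBu2AlH (1.1 equiv), CH2Cl2, −78 °C; then MeOH, aq. potassium sodium tartrate
Reagents that add atoms: none
Why: Partial reduction of a methyl ester with iBu2AlH at low temperature stops at the aluminium hemiacetal, which releases the aldehyde on work-up. The primary bromide is inert to the hydride at −78 °C.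

Step 3
Reactants: 4 15-bromopentadecanal
Product: 5 2-(14-bromotetradecyl)-1,3-dioxolane
Conditions: HOCH2CH2OH, TsOH·H2O (cat.), toluene, reflux (Dean–Stark)
Reagents that add atoms: ethane-1,2-diol (OCCO)
Why: Acid-catalysed acetalisation driven by azeotropic removal of water. The dioxolane masks the future B6 carbon against the Grignard reagent, the thiolate and the rhodium carbenoid of steps 4–6.

Step 4
Reactants: 5 2-(14-bromotetradecyl)-1,3-dioxolane; 6 1-bromo-3,5-dimethoxybenzene
Product: 8 2-[14-(3,5-dimethoxyphenyl)tetradecyl]-1,3-dioxolane, via (3,5-dimethoxyphenyl)magnesium bromide 7 (not isolated)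
Conditions: 6, Mg, THF, reflux; then 5, Li2CuCl4 (3 mol%), THF, −10 °C to rt
Reagents that add atoms: none
Why: Copper-catalysed (Kochi-type) cross-coupling of an aryl Grignard reagent with a primary alkyl bromide forms the A3–C14 bond. The acetal is inert to the organomagnesium reagent, and the symmetric aryl unit leaves no regiochemical question.

Step 5
Reactants: 8 2-[14-(3,5-dimethoxyphenyl)tetradecyl]-1,3-dioxolane
Product: 9 3-[14-(1,3-dioxolan-2-yl)tetradecyl]-5-methoxyphenol
Conditions: NaSEt (3 equiv), DMF, 140 °C; then cold 1 M HCl to pH 6
Reagents that add atoms: none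
Why: SN2 demethylation of an aryl methyl ether by thiolate. The phenoxide formed after the first cleavage deactivates the ring toward a second one, so mono-demethylation of the 5-alkylresorcinol dimethyl ether is expected. The acetal is stable to the basic medium.

Step 6
Reactants: 9 3-[14-(1,3-dioxolan-2-yl)tetradecyl]-5-methoxyphenol; 10 dimethyl (1-diazo-2-oxopropyl)phosphonate
Product: 11 dimethyl (1-{3-[14-(1,3-dioxolan-2-yl)tetradecyl]-5-methoxyphenoxy}-2-oxopropyl)phosphonate (racemic)
Conditions: Rh2(OAc)4 (2 mol%), toluene, 90 °C, slow addition of 10
Reagents that add atoms: none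
Why: Rhodium-carbenoid O–H insertion: loss of dinitrogen gives an electrophilic carbenoid, the phenol oxygen adds to it, and a proton shift gives the α-aryloxy β-ketophosphonate. The O–B1 bond is thus made at an sp3 carbon. The new stereocentre at B1 is formed racemic and is destroyed in step 8.

Step 7
Reactants: 11 dimethyl (1-{3-[14-(1,3-dioxolan-2-yl)tetradecyl]-5-methoxyphenoxy}-2-oxopropyl)phosphonate
Product: 12 dimethyl {1-[3-methoxy-5-(15-oxopentadecyl)phenoxy]-2-oxopropyl}phosphonate (racemic)
Conditions: 1 M HCl, THF, rt
Reagents that add atoms: water (O)
Why: Acid-catalysed hydrolysis of the dioxolane releases the aldehyde. The β-ketophosphonate, its methyl esters and the aryl ethers should tolerate dilute acid at room temperature, and 12 is used directly.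

Step 8
Reactants: 12 dimethyl {1-[3-methoxy-5-(15-oxopentadecyl)phenoxy]-2-oxopropyl}phosphonate
Product: 13 1-[(3Z)-21-methoxy-2-oxabicyclo[17.3.1]tricosa-1(23),3,19,21-tetraen-3-yl]ethan-1-one (20-membered α-aryloxy enone; C3 = B1, C4 = B6)
Conditions: LiCl, DBU, MeCN, rt, syringe-pump addition of 12 (final concentration about 1 mM)
Reagents that add atoms: none
Why: Intramolecular Horner–Wadsworth–Emmons olefination under Masamune–Roush conditions: lithium coordination to the phosphoryl and ketone oxygens lets DBU remove the proton at B1, the chelated carbanion adds to the chain aldehyde carbon B6, and the oxaphosphetane collapses with loss of dimethyl phosphate to give the B1=B6 double bond. The closest known reaction type is the Horner–Wadsworth–Emmons macrocyclisation of ω-formyl β-ketophosphonates to macrocyclic enones, together with the olefination of α-aryloxy phosphonates made by carbenoid O–H insertion. The 20-membered ring closes in the addition step in a 20-exo-trig mode, with the carbonyl oxygen outside the ring. No stereocentre is formed; the racemic centre at B1 becomes sp2, and the alkene geometry (expected with acetyl trans to the chain, i.e. Z) does not matter because B6 is saturated in step 9 and aromatic after step 11. The selectivity needed is ring closure over intermolecular olefination; it is secured by slow addition into a dilute solution, by each molecule carrying exactly one donor and one acceptor, and by the long strap, which lets the ends meet without strain. Chemoselectivity follows from acidity: the proton at B1, flanked by phosphoryl, ketone and aryloxy groups, is far more acidic than the methyl ketone or the aldehyde α-protons, so the mild amine base should act only there.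

Step 9
Reactants: 13 1-[(3Z)-21-methoxy-2-oxabicyclo[17.3.1]tricosa-1(23),3,19,21-tetraen-3-yl]ethan-1-one; 14 dimethyl malonate
Product: 16 methyl 1⁵-methoxy-3⁴,3⁶-dioxo-2-oxa-1(1,3)-benzena-3(1,2)-cyclohexanacycloheptadecaphane-3³-carboxylate (ring B as a 2,4-dioxocyclohexanecarboxylate; diastereomer mixture), via Michael adduct 15 (not isolated)
Conditions: NaOMe, MeOH, reflux; then aq. HCl
Reagents that add atoms: none
Why: Michael–Claisen annulation: the malonate anion adds to B6, the only acceptor carbon, and the methyl ketone enolate (B3) then acylates one malonate ester (B4) to close the six-membered ring. Formation of the stabilised β-diketone enolate pulls the equilibria forward. The stereocentres at B1, B5 and B6 form as a mixture and are all removed by step 11.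

Step 10
Reactants: 16 methyl 1⁵-methoxy-3⁴,3⁶-dioxo-2-oxa-1(1,3)-benzena-3(1,2)-cyclohexanacycloheptadecaphane-3³-carboxylate
Product: 18 1⁵-methoxy-2-oxa-1(1,3)-benzena-3(1,2)-cyclohexanacycloheptadecaphane-3⁴,3⁶-dione (4-aryloxy-5-alkylcyclohexane-1,3-dione; diastereomer mixture), via keto acid 17 (not isolated)
Conditions: aq. NaOH, MeOH, reflux; then HCl to pH 1, 70 °C
Reagents that add atoms: none
Why: Saponification of the ester, then decarboxylation of the resulting β-keto acid on acidification and warming; this is the classical second stage of the enone-plus-malonate route to 5-alkylcyclohexane-1,3-diones. The diaryl-type ether at B1 has no β-carbanion pathway for elimination and should survive.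

Step 11
Reactants: 18 1⁵-methoxy-2-oxa-1(1,3)-benzena-3(1,2)-cyclohexanacycloheptadecaphane-3⁴,3⁶-dione
Product: 19 1⁵,3⁴,3⁶-trimethoxy-2-oxa-1(1,3),3(1,2)-dibenzenacycloheptadecaphane
Conditions: I2 (2.2 equiv), MeOH, reflux
Reagents that add atoms: methanol (CO)
Why: Iodine-in-methanol aromatisation of a cyclohexane-1,3-dione: acid-catalysed formation of the methyl enol ethers, α-iodination, loss of hydrogen iodide and tautomerisation give the resorcinol dimethyl ether. The method leaves its own resorcinol dimethyl ether products uniodinated, and ring A is no more electron-rich than these, so it should be tolerated. Any partly methylated material converges in step 12.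

Step 12
Reactants: 19 1⁵,3⁴,3⁶-trimethoxy-2-oxa-1(1,3),3(1,2)-dibenzenacycloheptadecaphane
Product: 20 2-oxa-1(1,3),3(1,2)-dibenzenacycloheptadecaphane-1⁵,3⁴,3⁶-triol (target)
Conditions: BBr3 (6 equiv), CH2Cl2, −78 °C to rt; then MeOH, H2O (under argon)
Reagents that add atoms: none
Why: Lewis-acid cleavage of aryl methyl ethers: bromide attacks the methyl group of each boron–ether adduct, and hydrolysis releases the three phenols. The diaryl ether has no sp3 C–O bond and is not cleaved.

## Compound list

1 | pentadecanolide (oxacyclohexadecan-2-one) | O=C1CCCCCCCCCCCCCCO1 | starting material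
2 | 15-bromopentadecanoic acid | OC(=O)CCCCCCCCCCCCCCBr | intermediate (not isolated)
3 | methyl 15-bromopentadecanoate | COC(=O)CCCCCCCCCCCCCCBr | intermediate
4 | 15-bromopentadecanal | O=CCCCCCCCCCCCCCCBr | intermediate
5 | 2-(14-bromotetradecyl)-1,3-dioxolane | BrCCCCCCCCCCCCCCC1OCCO1 | intermediate
6 | 1-bromo-3,5-dimethoxybenzene | COc1cc(Br)cc(OC)c1 | starting material
7 | (3,5-dimethoxyphenyl)magnesium bromide | COc1cc([Mg]Br)cc(OC)c1 | intermediate (not isolated)
8 | 2-[14-(3,5-dimethoxyphenyl)tetradecyl]-1,3-dioxolane | COc1cc(CCCCCCCCCCCCCCC2OCCO2)cc(OC)c1 | intermediate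
9 | 3-[14-(1,3-dioxolan-2-yl)tetradecyl]-5-methoxyphenol | COc1cc(O)cc(CCCCCCCCCCCCCCC2OCCO2)c1 | intermediate
10 | dimethyl (1-diazo-2-oxopropyl)phosphonate | CC(=O)C(=[N+]=[N-])P(=O)(OC)OC | starting material
11 | dimethyl (1-{3-[14-(1,3-dioxolan-2-yl)tetradecyl]-5-methoxyphenoxy}-2-oxopropyl)phosphonate (racemic) | COc1cc(CCCCCCCCCCCCCCC2OCCO2)cc(OC(C(C)=O)P(=O)(OC)OC)c1 | intermediate
12 | dimethyl {1-[3-methoxy-5-(15-oxopentadecyl)phenoxy]-2-oxopropyl}phosphonate (racemic) | COc1cc(CCCCCCCCCCCCCCC=O)cc(OC(C(C)=O)P(=O)(OC)OC)c1 | intermediate
13 | 1-[(3Z)-21-methoxy-2-oxabicyclo[17.3.1]tricosa-1(23),3,19,21-tetraen-3-yl]ethan-1-one | COc1cc2cc(c1)O/C(C(C)=O)=C\CCCCCCCCCCCCCC2 | intermediate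
14 | dimethyl malonate | COC(=O)CC(=O)OC | starting material
15 | dimethyl 2-[3-acetyl-21-methoxy-2-oxabicyclo[17.3.1]tricosa-1(23),19,21-trien-4-yl]propanedioate (diastereomer mixture) | COc1cc2cc(c1)OC(C(C)=O)C(C(C(=O)OC)C(=O)OC)CCCCCCCCCCCCCC2 | intermediate (not isolated)
16 | methyl 1⁵-methoxy-3⁴,3⁶-dioxo-2-oxa-1(1,3)-benzena-3(1,2)-cyclohexanacycloheptadecaphane-3³-carboxylate (diastereomer mixture) | COc1cc2cc(c1)OC1C(=O)CC(=O)C(C(=O)OC)C1CCCCCCCCCCCCCC2 | intermediate
17 | 1⁵-methoxy-3⁴,3⁶-dioxo-2-oxa-1(1,3)-benzena-3(1,2)-cyclohexanacycloheptadecaphane-3³-carboxylic acid (diastereomer mixture) | COc1cc2cc(c1)OC1C(=O)CC(=O)C(C(O)=O)C1CCCCCCCCCCCCCC2 | intermediate (not isolated)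
18 | 1⁵-methoxy-2-oxa-1(1,3)-benzena-3(1,2)-cyclohexanacycloheptadecaphane-3⁴,3⁶-dione (diastereomer mixture) | COc1cc2cc(c1)OC1C(=O)CC(=O)CC1CCCCCCCCCCCCCC2 | intermediate
19 | 1⁵,3⁴,3⁶-trimethoxy-2-oxa-1(1,3),3(1,2)-dibenzenacycloheptadecaphane | COc1cc2cc(c1)Oc1c(OC)cc(OC)cc1CCCCCCCCCCCCCC2 | intermediate
20 | 2-oxa-1(1,3),3(1,2)-dibenzenacycloheptadecaphane-1⁵,3⁴,3⁶-triol | Oc1cc2cc(c1)Oc1c(O)cc(O)cc1CCCCCCCCCCCCCC2 | target

## Step count and risk

Total step count: 12. Longest linear sequence: 12 steps (1 → 3 → 4 → 5 → 8 → 9 → 11 → 12 → 13 → 16 → 18 → 19 → 20); 6, 10 and 14 enter as purchased reagents.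

**Step 8 (key step).**
- Risk: intermolecular olefination to cyclic dimers and oligomers, because the strap gives no conformational bias toward the monomeric ring. Base-induced self-aldol of the aldehyde during the long addition is a further risk. The α-oxygenated, fully substituted carbanion also adds more slowly than a simple ketophosphonate anion.
- Fallback (sets out from 7, made from 6 as in step 4, and returns at 13): the ring is closed by metathesis within the strap, after the enone has been made intermolecularly.
  - Copper-catalysed coupling of 7 with 11-bromoundec-1-ene gives 1,3-dimethoxy-5-(undec-10-en-1-yl)benzene F1.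
  - NaSEt in DMF gives 3-methoxy-5-(undec-10-en-1-yl)phenol F2.
  - O–H insertion of 10 (Rh2(OAc)4) gives dimethyl {1-[3-methoxy-5-(undec-10-en-1-yl)phenoxy]-2-oxopropyl}phosphonate F3.
  - Intermolecular Horner–Wadsworth–Emmons reaction with hex-5-enal (LiCl, DBU) gives (3Z)-3-[3-methoxy-5-(undec-10-en-1-yl)phenoxy]nona-3,8-dien-2-one F4.
  - Ring-closing metathesis of the two terminal alkenes (second-generation Grubbs catalyst, dilute CH2Cl2, 40 °C) closes the 20-membered ring at C4–C5 of the strap and gives 1-[(3Z)-21-methoxy-2-oxabicyclo[17.3.1]tricosa-1(23),3,8,19,21-pentaen-3-yl]ethan-1-one F5.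
  - Hydrogenation with RhCl(PPh3)3 and H2, which reduces the disubstituted chain alkene in preference to the trisubstituted conjugated enone, gives 13.

**Step 9.**
- Risk: sluggish or reversible conjugate addition, because the aryloxy oxygen on B1 donates into the alkene and lowers the electrophilicity of B6. Methoxide-induced deconjugation of the enone toward C1 of the strap could also drain material.
- Fallback (from 13, returning at 18): Lewis-acid activation replaces the basic Michael step.
  - Mukaiyama–Michael addition of 1-methoxy-1-(trimethylsilyloxy)ethene (TiCl4, CH2Cl2, −78 °C), with the Lewis acid chelated between the ketone and aryloxy oxygens, gives methyl 2-[3-acetyl-21-methoxy-2-oxabicyclo[17.3.1]tricosa-1(23),19,21-trien-4-yl]acetate F6.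
  - Intramolecular Claisen condensation of the methyl ketone onto the ester (KOtBu, THF) closes ring B and gives 18 directly, without a decarboxylation.

**Step 11.**
- Risk: electrophilic iodination of one of the electron-rich rings if hydrogen iodide is lost from the medium. Ionisation at B1 after iodination there, with loss of the ring A phenol, would open the macrocycle. Incomplete O-methylation would give a mixture of ethers, which is harmless.
- Fallback (from 18, returning at 20): a halogen-free dehydrogenation through silyl enol ethers.
  - Me3SiOTf and Et3N give the bis(trimethylsilyl) dienol ether of 18 F7 (silyloxy groups on B2 and B4, double bonds B2=B3 and B4=B5).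
  - Saegusa–Ito-type oxidation (Pd(OAc)2 cat., O2, DMSO) gives 1⁵-methoxy-3⁴,3⁶-bis(trimethylsilyloxy)-2-oxa-1(1,3),3(1,2)-dibenzenacycloheptadecaphane F8.
  - Dilute HCl in the work-up cleaves the silyl ethers to 1⁵-methoxy-2-oxa-1(1,3),3(1,2)-dibenzenacycloheptadecaphane-3⁴,3⁶-diol F9.
  - BBr3 under the conditions of step 12 then gives 20.

**Step 6.**
- Risk: attack of the carbenoid on the electron-rich ring of 9 (cyclopropanation or formal C–H insertion) instead of the hydroxyl group, Wolff rearrangement of the acyl carbenoid, or ylide formation at an acetal oxygen.
- Fallback (from 9, returning at 11): the ether bond is made by alkylation and the acetyl group added afterwards.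
  - O-Alkylation with (dimethoxyphosphoryl)methyl trifluoromethanesulfonate (Cs2CO3, MeCN, 0 °C) gives dimethyl ({3-[14-(1,3-dioxolan-2-yl)tetradecyl]-5-methoxyphenoxy}methyl)phosphonate F10.
  - Deprotonation (LiN(iPr)2, 2 equiv, THF, −78 °C) and C-acylation with N-methoxy-N-methylacetamide give 11.

**Step 4.**
- Risk: homocoupling of the aryl Grignard reagent, halogen–magnesium exchange with the alkyl bromide, or elimination of the bromide. Aryl Grignard reagents couple more slowly than alkyl ones under copper catalysis.
- Fallback (from 5 and 6, returning at 8): the polarity is reversed.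
  - Zinc insertion into 5 (Zn dust, LiCl, THF, 50 °C) gives [14-(1,3-dioxolan-2-yl)tetradecyl]zinc bromide F11.
  - Negishi coupling with 6 (Pd(OAc)2, SPhos, THF) gives 8.

## Further compounds

F1 | step 8 | 1,3-dimethoxy-5-(undec-10-en-1-yl)benzene | COc1cc(CCCCCCCCCC=C)cc(OC)c1
F2 | step 8 | 3-methoxy-5-(undec-10-en-1-yl)phenol | COc1cc(O)cc(CCCCCCCCCC=C)c1
F3 | step 8 | dimethyl {1-[3-methoxy-5-(undec-10-en-1-yl)phenoxy]-2-oxopropyl}phosphonate (racemic) | COc1cc(CCCCCCCCCC=C)cc(OC(C(C)=O)P(=O)(OC)OC)c1
F4 | step 8 | (3Z)-3-[3-methoxy-5-(undec-10-en-1-yl)phenoxy]nona-3,8-dien-2-one | COc1cc(CCCCCCCCCC=C)cc(O/C(C(C)=O)=C\CCCC=C)c1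
F5 | step 8 | 1-[(3Z)-21-methoxy-2-oxabicyclo[17.3.1]tricosa-1(23),3,8,19,21-pentaen-3-yl]ethan-1-one (E/Z mixture at C8) | COc1cc2cc(c1)O/C(C(C)=O)=C\CCCC=CCCCCCCCCC2
F6 | step 9 | methyl 2-[3-acetyl-21-methoxy-2-oxabicyclo[17.3.1]tricosa-1(23),19,21-trien-4-yl]acetate (diastereomer mixture) | COc1cc2cc(c1)OC(C(C)=O)C(CC(=O)OC)CCCCCCCCCCCCCC2
F7 | step 11 | bis(trimethylsilyl) dienol ether of 18 (silyloxy on B2 and B4; B2=B3 and B4=B5) | COc1cc2cc(c1)OC1C(O[Si](C)(C)C)=CC(O[Si](C)(C)C)=CC1CCCCCCCCCCCCCC2
F8 | step 11 | 1⁵-methoxy-3⁴,3⁶-bis(trimethylsilyloxy)-2-oxa-1(1,3),3(1,2)-dibenzenacycloheptadecaphane | COc1cc2cc(c1)Oc1c(O[Si](C)(C)C)cc(O[Si](C)(C)C)cc1CCCCCCCCCCCCCC2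
F9 | step 11 | 1⁵-methoxy-2-oxa-1(1,3),3(1,2)-dibenzenacycloheptadecaphane-3⁴,3⁶-diol | COc1cc2cc(c1)Oc1c(O)cc(O)cc1CCCCCCCCCCCCCC2
F10 | step 6 | dimethyl ({3-[14-(1,3-dioxolan-2-yl)tetradecyl]-5-methoxyphenoxy}methyl)phosphonate | COc1cc(CCCCCCCCCCCCCCC2OCCO2)cc(OCP(=O)(OC)OC)c1
F11 | step 4 | [14-(1,3-dioxolan-2-yl)tetradecyl]zinc bromide | Br[Zn]CCCCCCCCCCCCCCC1OCCO1
A1 | alternative 1 | 3⁴,3⁶-dimethoxy-2-oxa-1(1,3),3(1,2)-dibenzenacycloheptadecaphan-1⁵-ol | Oc1cc2cc(c1)Oc1c(OC)cc(OC)cc1CCCCCCCCCCCCCC2
A2 | alternative 1 | 17-[2-(ethynyloxy)-3,5-dimethoxyphenyl]-1-diazo-3-methylideneheptadecan-2-one | C=C(C(=O)C=[N+]=[N-])CCCCCCCCCCCCCCc1cc(OC)cc(OC)c1OC#C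
A3 | alternative 2 | 20-membered diyne, 1⁵,3⁴,3⁶-trimethoxy-2-oxa-1(1,3),3(1,2)-dibenzenacycloheptadecaphane-4,16-diyne | COc1cc2cc(c1)Oc1c(OC)cc(OC)cc1C#CCCCCCCCCCCC#C2
A4 | alternative 2 | 1-ethynyl-2-(3-ethynyl-5-methoxyphenoxy)-3,5-dimethoxybenzene | COc1cc(C#C)cc(c1)Oc1c(OC)cc(OC)cc1C#C
A5 | alternative 2 | 1,10-diiododecane | ICCCCCCCCCCI
A6 | alternative 3 | 1⁵-hydroxy-2-oxa-1(1,3),3(1,2)-dibenzenacycloheptadecaphane-3⁴,3⁶-dicarbaldehyde | Oc1cc2cc(c1)Oc1c(C=O)cc(C=O)cc1CCCCCCCCCCCCCC2
A7 | alternative 3 | 5-[14-(3,5-dihydroxyphenyl)tetradecyl]-4-fluorobenzene-1,3-dicarbaldehyde | O=Cc1cc(C=O)c(F)c(CCCCCCCCCCCCCCc2cc(O)cc(O)c2)c1
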